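**Plan**
- Retrosynthesis: remove the late groups first (the C10–C11 oxirane oxygen and the two angelate C–O bonds), then cut C7–C8, then take the ring back to (S)-carvone (C3–Cl/C2–OH from a 2,3-epoxide, C1–O and C6–O from carbonyl chemistry, the C7 enol triflate from the isopropenyl group).
- Enabling feature: C7 is the sp2 carbon of the exocyclic 1,1-disubstituted C7=CH2 alkene on ring C5 and C8 is an oxygen-bearing sp3 carbon; this 2-substituted allylic alcohol is the retron of an alkenylchromium(III) addition to an aldehyde.
- Forward: the cyclohexane ring is that of carvone (no carbocycle is built). It is oxygenated and chlorinated, the isopropenyl group is cut to an acetyl group and converted to an enol triflate, the C6 chain (4-methylpent-3-enal) is joined by Ni/Cr coupling, both angelates are added, and the oxirane is closed last.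
- Stereochemistry: C5 from (S)-carvone; C1 by Luche reduction; C2/C3 by hydroxyl-directed epoxidation and trans-diaxial chloride opening; C6 by oxidation and bulky-hydride reduction; C8 by the chiral ligand on chromium in the key step; C10 by Shi epoxidation.

Key step: step 12

Remark: locants follow carvone (ring C1–C6, C5 carries the side chain C7(=CH2)–C8–C9–C10–C11); β means the ring face of the C5 substituent, α the opposite face.

**Step 1**
Reactants: 1 (S)-(+)-carvone
Product: 3 (5R,6R)-6-hydroxycarvone (6α-OH; trans to isopropenyl), via potassium dienolate 2 (not isolated)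
Conditions: KHMDS, THF, −78 °C; then 2-(phenylsulfonyl)-3-phenyloxaziridine, −78 °C; aq. NH4Cl
Reagents that add atoms: 2-(phenylsulfonyl)-3-phenyloxaziridine, O=S(=O)(N1OC1c1ccccc1)c1ccccc1
Why: Davis oxidation: kinetic α′-deprotonation at C6 gives the cross-conjugated dienolate, which should be hydroxylated anti to the C5 isopropenyl group (6α-OH); this centre is only a handle and is reset in steps 6–7.

**Step 2**
Reactants: 3 (5R,6R)-6-hydroxycarvone
Product: 4 5β-isopropenyl-2-methylcyclohex-2-ene-1β,6α-diol
Conditions: NaBH4, CeCl3·7H2O, MeOH, −78 → 0 °C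
Reagents that add atoms: none
Why: Luche 1,2-reduction: axial hydride attack on the half-chair with equatorial C5 and C6 substituents should give the equatorial 1β-alcohol, cis to the isopropenyl group as in the carvone to cis-carveol reduction.

**Step 3**
Reactants: 4 1β,6α-diol
Product: 5 2β,3β-epoxy-5β-isopropenyl-2-methylcyclohexane-1β,6α-diol
Conditions: VO(acac)2 (cat.), t-BuOOH (decane), CH2Cl2, 0 °C → rt
Reagents that add atoms: tert-butyl hydroperoxide, CC(C)(C)OO
Why: Hydroxyl-directed vanadium-catalysed epoxidation: the allylic C1–OH should deliver oxygen to the syn (β) face of the ring alkene only, leaving the isopropenyl group untouched.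

**Step 4**
Reactants: 5 2β,3β-epoxy-1β,6α-diol
Product: 6 3α-chloro-5β-isopropenyl-2α-methylcyclohexane-1β,2β,6α-triol
Conditions: ClTi(OiPr)3 (from Ti(OiPr)4/TiCl4 3:1), CH2Cl2, 0 °C → rt; aq. tartaric acid
Reagents that add atoms: chlorotitanium triisopropoxide, CC(C)O[Ti](Cl)(OC(C)C)OC(C)C
Why: Titanium-assisted C3-opening of a 2,3-epoxy alcohol: chloride should attack the secondary carbon anti to the oxirane, which is both the Fürst–Plattner (trans-diaxial) and the less hindered position, giving 3α-Cl with inversion and keeping the 2β tertiary OH.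

**Step 5**
Reactants: 6 3α-chloro-1β,2β,6α-triol
Product: 7 1β,2β-O-isopropylidene derivative of 6 (6α-OH free)
Conditions: Me2C(OMe)2, PPTS (cat.), acetone, rt
Reagents that add atoms: 2,2-dimethoxypropane, COC(C)(C)OC
Why: Acetonide formation under thermodynamic control: only C1/C2 is a cis-1,2-diol (C1/C6 is trans-diequatorial), so the cis-fused dioxolane should form selectively; it frees 6-OH for inversion and ties up the tertiary OH so that the chlorohydrin cannot close in later base steps.

**Step 6**
Reactants: 7 acetonide alcohol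
Product: 8 3α-chloro-1β,2β-O-isopropylidene-5β-isopropenyl-2α-methylcyclohexan-6-one
Conditions: Dess–Martin periodinane, NaHCO3, CH2Cl2, 0 °C; used directly
Reagents that add atoms: none
Why: Dess–Martin oxidation of the only free hydroxyl under buffered conditions; the ketone is carried on at once because C5–H is now α to a carbonyl and allylic.

**Step 7**
Reactants: 8 6-ketone
Product: 9 6β-alcohol (all-cis C5/C6/C1)
Conditions: L-Selectride, THF, −78 °C; aq. NH4Cl
Reagents that add atoms: none
Why: Bulky-hydride reduction of a cyclohexanone flanked by two equatorial substituents: equatorial attack, reinforced by the axial C2 oxygen blocking the axial trajectory, should give the axial 6β-OH, cis to O1 and to the C5 substituent.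

**Step 8**
Reactants: 9 6β-alcohol
Product: 10 6β-O-TBS ether of 9
Conditions: TBSOTf, 2,6-lutidine, CH2Cl2, −78 → 0 °C
Reagents that add atoms: tert-butyldimethylsilyl triflate, CC(C)(C)[Si](C)(C)OS(=O)(=O)C(F)(F)F
Why: Silyl triflate silylation of a hindered axial secondary alcohol; TBS is chosen to survive the later acetonide cleavage and esterification.

**Step 9**
Reactants: 10 TBS ether
Product: 12 5β-acetyl compound (methyl ketone), via secondary ozonide 11 (not isolated)
Conditions: O3, CH2Cl2, −78 °C; then Me2S, −78 °C → rt
Reagents that add atoms: ozone, [O-][O+]=O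
Why: Ozonolysis with reductive work-up; the isopropenyl group is the only alkene in 10.

**Step 10**
Reactants: 12 methyl ketone
Product: 14 C7 enol triflate (1-substituted vinyl triflate), via potassium enolate 13 (not isolated)
Conditions: KHMDS, THF, −78 °C; then N-(5-chloro-2-pyridyl)bis(trifluoromethanesulfonimide), −78 °C; aq. NH4Cl
Reagents that add atoms: N-(5-chloropyridin-2-yl)-1,1,1-trifluoro-N-(trifluoromethylsulfonyl)methanesulfonamide, O=S(=O)(N(c1ccc(Cl)cn1)S(=O)(=O)C(F)(F)F)C(F)(F)F
Why: Kinetic enolisation at the methyl group (not at the hindered C5 methine, which also avoids β-elimination of the 6-silyloxy group) followed by O-triflation should give the 1,1-disubstituted enol triflate.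

**Step 11**
Reactants: 15 4-methylpent-3-en-1-ol
Product: 16 4-methylpent-3-enal
Conditions: Dess–Martin periodinane, NaHCO3, CH2Cl2, 0 °C; used as a fresh solution
Reagents that add atoms: none
Why: Buffered Dess–Martin oxidation of a homoallylic alcohol should give the β,γ-unsaturated aldehyde without conjugation.

**Step 12**
Reactants: 14 enol triflate; 16 4-methylpent-3-enal
Product: 17 (8S)-allylic alcohol (C7–C8 joined; acetonide and TBS in place)
Conditions: CrCl2, chiral (4,5-dihydrooxazol-2-yl)aryl methanesulfonamide ligand (antipode for Re-face addition), Et3N, NiCl2 (cat.), MeCN/THF, rt; aq. EDTA work-up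
Reagents that add atoms: none
Why: Ni(0) inserts into the C7–OTf bond of 14 and transmetallates to Cr(III); the ligand-bound alkenylchromium(III) adds to the aldehyde carbon of 16 through a closed, Cr–O-organised transition state, forming C7–C8 and the chromium alkoxide of 17. The closest known reaction type is the ligand-controlled asymmetric Nozaki–Hiyama–Kishi coupling of 2-substituted alkenyl iodides or triflates with aldehydes to give 2-substituted allylic alcohols. No ring is closed. The one new stereocentre, C8, is set by the chiral ligand on chromium (reagent control; Re-face attack on the aldehyde gives 8S), so any mismatch with the C5/C6 centres can be probed with the other ligand antipode. The step needs chemoselectivity for the aldehyde beside a secondary alkyl chloride, an acetonide, a silyl ether and a skipped alkene, and it must not enolise or conjugate the β,γ-unsaturated aldehyde; the non-basic, weakly nucleophilic organochromium reagent should secure both. Regiochemistry is fixed because the metal sits on C7 of the preformed 1,1-disubstituted alkene.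

**Step 13**
Reactants: 17 (8S)-allylic alcohol
Product: 18 (8S)-1β,2β,8-triol (6β-O-TBS, 3α-Cl)
Conditions: AcOH–H2O–THF (3:1:1), 45 °C
Reagents that add atoms: none
Why: Acid-catalysed acetal hydrolysis should free the cis-1,2-diol while the hindered secondary TBS ether, the allylic alcohol and the trisubstituted alkene survive buffered aqueous acetic acid.

**Step 14**
Reactants: 18 triol; 19 angelic acid (2 equiv)
Product: 20 1,8-di-O-angeloyl-6-O-TBS compound
Conditions: 19, 2,4,6-trichlorobenzoyl chloride, Et3N, toluene, rt; then 18, toluene, 80 °C (no DMAP)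
Reagents that add atoms: none
Why: Yamaguchi-type esterification with the preformed mixed anhydride and no nucleophilic catalyst should acylate both secondary hydroxyls (C1 and C8), leave the tertiary C2–OH free, and keep the Z (angelate) geometry.

**Step 15**
Reactants: 20 bis-angelate TBS ether
Product: 21 1,8-di-O-angeloyl-6β-ol (10,11-alkene)
Conditions: HF·pyridine, pyridine, THF, 0 °C → rt
Reagents that add atoms: none
Why: Buffered acidic desilylation avoids base, so the chlorohydrin should not close and no angeloyl group should migrate to the cis 6-OH; it is done before epoxidation so that no oxirane meets HF.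

**Step 16**
Reactants: 21 bis-angelate diol
Product: 22 target, (1S,2S,3S,5R,6S)-3-chloro-2,6-dihydroxy-2-methyl-5-{(3S)-4-[(2R)-3,3-dimethyloxiran-2-yl]-3-[(Z)-2-methylbut-2-enoyloxy]but-1-en-2-yl}cyclohexyl (Z)-2-methylbut-2-enoate
Conditions: D-fructose-derived Shi ketone (0.3–0.5 equiv), Oxone, NaHCO3 (pH ≈ 8), Bu4NHSO4 (cat.), MeCN–CH2(OMe)2–aq. Na2EDTA, 0 °C
Reagents that add atoms: potassium peroxymonosulfate (Oxone), [K+].[O-]S(=O)(=O)OO
Why: Shi asymmetric epoxidation: the chiral dioxirane should epoxidise the electron-rich trisubstituted C10=C11 alkene in preference to the 1,1-disubstituted allylic-ester alkene and the two enoates, and the spiro transition-state model for the D-fructose-derived ketone predicts the 10R oxirane; near-neutral pH protects the chlorohydrin and esters.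

**Compound list**
1 | (S)-(+)-carvone | C=C(C)[C@H]1CC=C(C)C(=O)C1 | starting material
2 | potassium dienolate of carvone | [K+].C=C(C)[C@H]1CC=C(C)C([O-])=C1 | intermediate
3 | (5R,6R)-6-hydroxycarvone (6α-OH) | C=C(C)[C@H]1CC=C(C)C(=O)[C@@H]1O | intermediate
4 | 5β-isopropenyl-2-methylcyclohex-2-ene-1β,6α-diol | C=C(C)[C@H]1CC=C(C)[C@@H](O)[C@@H]1O | intermediate
5 | 2β,3β-epoxy-5β-isopropenyl-2-methylcyclohexane-1β,6α-diol | C=C(C)[C@H]1C[C@H]2O[C@@]2(C)[C@@H](O)[C@@H]1O | intermediate
6 | 3α-chloro-5β-isopropenyl-2α-methylcyclohexane-1β,2β,6α-triol | C=C(C)[C@H]1C[C@H](Cl)[C@@](C)(O)[C@@H](O)[C@@H]1O | intermediate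
7 | 1β,2β-O-isopropylidene derivative of 6 (6α-OH free) | C=C(C)[C@H]1C[C@H](Cl)[C@@]2(C)OC(C)(C)O[C@H]2[C@@H]1O | intermediate
8 | 6-ketone of 7 | C=C(C)[C@H]1C[C@H](Cl)[C@@]2(C)OC(C)(C)O[C@H]2C1=O | intermediate
9 | 6β-alcohol (C6 epimer of 7) | C=C(C)[C@H]1C[C@H](Cl)[C@@]2(C)OC(C)(C)O[C@H]2[C@H]1O | intermediate
10 | 6β-O-TBS ether of 9 | C=C(C)[C@H]1C[C@H](Cl)[C@@]2(C)OC(C)(C)O[C@H]2[C@H]1O[Si](C)(C)C(C)(C)C | intermediate
11 | secondary ozonide (1,2,4-trioxolane, epimers at the trioxolane carbon) of 10 | CC2(OCOO2)[C@H]1C[C@H](Cl)[C@@]3(C)OC(C)(C)O[C@H]3[C@H]1O[Si](C)(C)C(C)(C)C | intermediate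
12 | 5β-acetyl compound (methyl ketone) | CC(=O)[C@H]1C[C@H](Cl)[C@@]2(C)OC(C)(C)O[C@H]2[C@H]1O[Si](C)(C)C(C)(C)C | intermediate
13 | potassium enolate of 12 (terminal) | [K+].C=C([O-])[C@H]1C[C@H](Cl)[C@@]2(C)OC(C)(C)O[C@H]2[C@H]1O[Si](C)(C)C(C)(C)C | intermediate
14 | C7 enol triflate | C=C(OS(=O)(=O)C(F)(F)F)[C@H]1C[C@H](Cl)[C@@]2(C)OC(C)(C)O[C@H]2[C@H]1O[Si](C)(C)C(C)(C)C | intermediate
15 | 4-methylpent-3-en-1-ol | CC(C)=CCCO | starting material
16 | 4-methylpent-3-enal | CC(C)=CCC=O | intermediate
17 | (8S)-allylic alcohol (acetonide, TBS) | C=C([C@H](CC=C(C)C)O)[C@H]1C[C@H](Cl)[C@@]2(C)OC(C)(C)O[C@H]2[C@H]1O[Si](C)(C)C(C)(C)C | intermediate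
18 | (8S)-1β,2β,8-triol (6β-O-TBS) | C=C([C@H](CC=C(C)C)O)[C@H]1C[C@H](Cl)[C@@](C)(O)[C@@H](O)[C@H]1O[Si](C)(C)C(C)(C)C | intermediate
19 | angelic acid, (Z)-2-methylbut-2-enoic acid | C/C=C(/C)C(=O)O | starting material
20 | 1,8-di-O-angeloyl-6-O-TBS compound | C=C([C@H](CC=C(C)C)OC(=O)/C(C)=C\C)[C@H]1C[C@H](Cl)[C@@](C)(O)[C@@H](OC(=O)/C(C)=C\C)[C@H]1O[Si](C)(C)C(C)(C)C | intermediate
21 | 1,8-di-O-angeloyl-6β-ol (10,11-alkene) | C=C([C@H](CC=C(C)C)OC(=O)/C(C)=C\C)[C@H]1C[C@H](Cl)[C@@](C)(O)[C@@H](OC(=O)/C(C)=C\C)[C@H]1O | intermediate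
22 | target (CNP0158207.1) | C=C([C@H](C[C@H]1OC1(C)C)OC(=O)/C(C)=C\C)[C@H]1C[C@H](Cl)[C@@](C)(O)[C@@H](OC(=O)/C(C)=C\C)[C@H]1O | target

**Totals**
Total step count: 16. Longest linear sequence: 15 (steps 1–10 and 12–16).

**Steps most likely to fail**

Step 12. The risks are poor facial selectivity at C8 if the ring stereocentres override the ligand, and slow oxidative addition of the hindered α-branched triflate. The fallback sets out from 14 and 16. A ligand-free NiCl2/CrCl2 coupling (DMF–THF, rt) is run without regard to C8 and should give 17 mixed with its C8 epimer, 8-epi-17 F1. The mixture is oxidised (Dess–Martin periodinane, NaHCO3, CH2Cl2, 0 °C) to the single cross-conjugated 8-oxo enone F2. The carbinol centre is then set by CBS reduction ((R)-Me-oxazaborolidine, catecholborane, toluene, −78 °C; the α-branched alkenyl group acts as the large substituent), which comes back to the route at 17.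

Step 14. The risks are incomplete acylation of the hindered C1–OH, Z→E isomerisation of the angelate on long heating with amine, and closure of the chlorohydrin. The fallback sets out from 18. Both secondary hydroxyls are first acylated with the unhindered acid 2-[bis(2,2,2-trifluoroethoxy)phosphoryl]propanoic acid (EDC, DMAP cat., CH2Cl2, 0 °C) to give the bis-phosphonopropionate F3. A double Still–Gennari olefination (KHMDS 2.0 equiv, 18-crown-6, THF, −78 °C; then acetaldehyde) then builds both Z-trisubstituted enoates and comes back to the route at 20.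

Step 13. Acid strong enough to open the hindered cis-fused acetonide may also cleave the silyl ether, ionise the allylic C8 alcohol or hydrate the trisubstituted alkene. The fallback sets out from 14, which has neither an allylic alcohol nor a trisubstituted alkene. The acetonide is removed first (TFA–H2O–CH2Cl2, 0 °C) to give the triflate diol F4. The same Ni/Cr coupling with 16 (free hydroxyls are tolerated by alkenylchromium reagents) then comes back to the route directly at 18.

**Further compounds**
F1 | step 12 | 8-epi-17, the (8R)-allylic alcohol | C=C([C@@H](CC=C(C)C)O)[C@H]1C[C@H](Cl)[C@@]2(C)OC(C)(C)O[C@H]2[C@H]1O[Si](C)(C)C(C)(C)C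
F2 | step 12 | 8-oxo enone | C=C(C(=O)CC=C(C)C)[C@H]1C[C@H](Cl)[C@@]2(C)OC(C)(C)O[C@H]2[C@H]1O[Si](C)(C)C(C)(C)C
F3 | step 14 | 1,8-bis-O-{2-[bis(2,2,2-trifluoroethoxy)phosphoryl]propanoyl} derivative of 18 | C=C([C@H](CC=C(C)C)OC(=O)C(C)P(=O)(OCC(F)(F)F)OCC(F)(F)F)[C@H]1C[C@H](Cl)[C@@](C)(O)[C@@H](OC(=O)C(C)P(=O)(OCC(F)(F)F)OCC(F)(F)F)[C@H]1O[Si](C)(C)C(C)(C)C
F4 | step 13 | enol triflate 1β,2β-diol (acetonide removed from 14) | C=C(OS(=O)(=O)C(F)(F)F)[C@H]1C[C@H](Cl)[C@@](C)(O)[C@@H](O)[C@H]1O[Si](C)(C)C(C)(C)C
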